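**Retrosynthetic overview**

1. Target 20 ⇐ BCl3 removal of the chelated 5‑methyl ether and both benzyl ethers ⇐ 3‑methoxyflavone 19 ⇐ copper‑catalysed exchange of C3–I for C3–OMe on 3‑iodoflavone 18.
2. 18 ⇐ ICl‑induced demethylative iodocyclisation of diaryl ynone 17, forming O1–C2 and C3–I; ring C is the only ring made, rings A and B come from the starting arenes.
3. 17 ⇐ MnO2 oxidation ⇐ propargylic alcohol 16 ⇐ C3–C4 bond from the lithium acetylide of ring B alkyne 14 and ring A aldehyde 7.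
4. 7 ⇐ syringol 1 (O‑benzylation, dibromination, double methoxylation, lithiation/DMF); 14 ⇐ 2,5‑dimethoxybenzaldehyde 8 (Dakin oxidation, O‑benzylation, Vilsmeier formylation, Ohira–Bestmann).
5. Feature used: in ring C, O1 sits on C2 and C3 carries OMe; in ring A, C5 and C8a (both flanking C4a) bear oxygen and C6/C8 both bear OMe. A 2,6‑dimethoxyaryl ynone that is symmetric about its C1–C4 axis can therefore close O1–C2 through either ortho oxygen, and the electrophile left on C3 is later exchanged for OMe.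

Key step: step 11

Remark on the chemistry: the target is achiral; alcohol 16 is made as the racemate and its only stereocentre is removed in step 10.

**Route**

Step 1
Reactants: 1 2,6‑dimethoxyphenol (syringol)
Product: 2 2‑(benzyloxy)‑1,3‑dimethoxybenzene
Conditions: BnBr, K2CO3, DMF, 60 °C
Reagents that add atoms: benzyl bromide BrCc1ccccc1
Why: Williamson etherification of the phenoxide with a reactive benzylic bromide should proceed even for this doubly ortho‑substituted phenol in a dipolar aprotic solvent.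

Step 2
Reactants: 2 2‑(benzyloxy)‑1,3‑dimethoxybenzene
Product: 3 3‑(benzyloxy)‑1,5‑dibromo‑2,4‑dimethoxybenzene
Conditions: NBS (2.2 equiv), MeCN, 0 °C → rt, dark
Reagents that add atoms: N‑bromosuccinimide O=C1CCC(=O)N1Br
Why: Electrophilic aromatic bromination should go to the two carbons that are ortho to one methoxy group and para to the other, because the central benzyloxy group is twisted out of conjugation and does not activate its para carbon, as in the dibromination of 1,2,3‑trimethoxybenzene.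

Step 3
Reactants: 3 3‑(benzyloxy)‑1,5‑dibromo‑2,4‑dimethoxybenzene
Product: 4 3‑(benzyloxy)‑1,2,4,5‑tetramethoxybenzene
Conditions: NaOMe (excess), CuBr (20 mol %), MeOH–DMF, 110 °C
Reagents that add atoms: sodium methoxide [Na+].[O-]C
Why: Ullmann‑type CuBr‑catalysed methoxylation of aryl bromides with NaOMe is standard for polyalkoxybenzenes, and the benzyl ether is inert to methoxide.

Step 4
Reactants: 4 3‑(benzyloxy)‑1,2,4,5‑tetramethoxybenzene
Product: 7 4‑(benzyloxy)‑2,3,5,6‑tetramethoxybenzaldehyde, via aryllithium 5 (not isolated), via lithium aminoalkoxide 6 (not isolated)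
Conditions: n‑BuLi, TMEDA, THF, −20 → 0 °C; DMF, −78 °C → rt; then 1 M HCl
Reagents that add atoms: N,N‑dimethylformamide CN(C)C=O
Why: Directed ortho‑metalation should remove the only ring proton, which is acidified and coordinated by two flanking methoxy groups and is therefore taken faster than a benzylic proton of the ether, and the aryllithium is formylated by DMF through the stable aminoalkoxide (Bouveault‑type formylation).

Step 5
Reactants: 8 2,5‑dimethoxybenzaldehyde
Product: 10 2,5‑dimethoxyphenol, via aryl formate 9 (not isolated)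
Conditions: mCPBA, CH2Cl2, 0 °C → rt; then K2CO3 (cat.), MeOH, rt
Reagents that add atoms: meta‑chloroperbenzoic acid OOC(=O)c1cccc(Cl)c1
Why: Dakin‑type Baeyer–Villiger oxidation of an electron‑rich benzaldehyde proceeds with aryl migration to the formate, which mild methanolysis cleaves to the phenol.

Step 6
Reactants: 10 2,5‑dimethoxyphenol
Product: 11 2‑(benzyloxy)‑1,4‑dimethoxybenzene
Conditions: BnBr, K2CO3, DMF, rt
Reagents that add atoms: benzyl bromide BrCc1ccccc1
Why: Williamson etherification of an unhindered phenoxide with benzyl bromide is routine.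

Step 7
Reactants: 11 2‑(benzyloxy)‑1,4‑dimethoxybenzene
Product: 13 4‑(benzyloxy)‑2,5‑dimethoxybenzaldehyde, via iminium chloride 12 (not isolated)
Conditions: POCl3, DMF, 0 → 70 °C; then H2O
Reagents that add atoms: N,N‑dimethylformamide CN(C)C=O; water O
Why: Vilsmeier–Haack formylation should attack the carbon para to the benzyloxy group and ortho to a methoxy group, the most activated and least hindered site of this 1,2,4‑trialkoxybenzene, as in the formylation of 1,2,4‑trimethoxybenzene.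

Step 8
Reactants: 13 4‑(benzyloxy)‑2,5‑dimethoxybenzaldehyde
Product: 14 1‑(benzyloxy)‑4‑ethynyl‑2,5‑dimethoxybenzene
Conditions: dimethyl (1‑diazo‑2‑oxopropyl)phosphonate, K2CO3, MeOH, rt
Reagents that add atoms: dimethyl (1‑diazo‑2‑oxopropyl)phosphonate CC(=O)C(=[N+]=[N-])P(=O)(OC)OC
Why: Seyferth–Gilbert homologation in the Ohira–Bestmann variant converts an aryl aldehyde into the terminal alkyne under mild carbonate conditions that leave the ethers untouched.

Step 9
Reactants: 14 1‑(benzyloxy)‑4‑ethynyl‑2,5‑dimethoxybenzene; 7 4‑(benzyloxy)‑2,3,5,6‑tetramethoxybenzaldehyde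
Product: 16 rac‑1‑[4‑(benzyloxy)‑2,3,5,6‑tetramethoxyphenyl]‑3‑[4‑(benzyloxy)‑2,5‑dimethoxyphenyl]prop‑2‑yn‑1‑ol, via lithium acetylide 15 (not isolated)
Conditions: n‑BuLi, THF, −78 °C; then 7, −78 → 0 °C; aq. NH4Cl
Reagents that add atoms: none
Why: 1,2‑Addition of a lithium acetylide to an aldehyde is fast and the small linear nucleophile reaches the carbonyl between the two ortho methoxy groups; the carbinol centre forms as the racemate and is removed in step 10.

Step 10
Reactants: 16 rac‑1‑[4‑(benzyloxy)‑2,3,5,6‑tetramethoxyphenyl]‑3‑[4‑(benzyloxy)‑2,5‑dimethoxyphenyl]prop‑2‑yn‑1‑ol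
Product: 17 1‑[4‑(benzyloxy)‑2,3,5,6‑tetramethoxyphenyl]‑3‑[4‑(benzyloxy)‑2,5‑dimethoxyphenyl]prop‑2‑yn‑1‑one
Conditions: MnO2 (activated, excess), CH2Cl2, rt
Reagents that add atoms: none
Why: Activated MnO2 oxidises alcohols that are both benzylic and propargylic selectively to ynones without touching the ethers or the alkyne.

Step 11
Reactants: 17 1‑[4‑(benzyloxy)‑2,3,5,6‑tetramethoxyphenyl]‑3‑[4‑(benzyloxy)‑2,5‑dimethoxyphenyl]prop‑2‑yn‑1‑one
Product: 18 7‑(benzyloxy)‑2‑[4‑(benzyloxy)‑2,5‑dimethoxyphenyl]‑3‑iodo‑5,6,8‑trimethoxy‑4H‑chromen‑4‑one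
Conditions: ICl (1.2–1.5 equiv, slow addition), CH2Cl2, −78 °C; aq. Na2S2O3
Reagents that add atoms: iodine monochloride ClI
Why: ICl delivers I+ to the alkyne of 17 to give an iodonium ion whose positive charge sits on the ring B‑bearing carbon (future C2), where the 2'‑OMe and 4'‑OBn donors stabilise it; the oxygen of either ortho methoxy group of ring A attacks that carbon anti to iodine, and chloride then removes the methyl group of the aryl(methyl)oxonium ion as MeCl. The closest known reaction type is the ICl‑induced cyclisation of 2‑methoxyaryl alkynones to 3‑iodochromones. Ring C closes in the 6‑endo‑dig mode through O1–C2 while C3–I forms in the same event, and no stereocentre is created. Three selectivities are needed: 6‑endo over 5‑exo closure (secured by the Michael polarity of the ynone and the donor aryl group on C2), closure by a ring A oxygen and not by the 2'‑methoxy oxygen of ring B (that 5‑endo path would have to attack the electron‑poor carbon next to C=O), and alkyne activation ahead of iodination of ring B (secured by −78 °C, slow addition and a small excess of ICl). Because the two ortho methoxy groups of ring A are equivalent by symmetry only one chromone can form, and the unused one becomes the 5‑OMe.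

Step 12
Reactants: 18 7‑(benzyloxy)‑2‑[4‑(benzyloxy)‑2,5‑dimethoxyphenyl]‑3‑iodo‑5,6,8‑trimethoxy‑4H‑chromen‑4‑one
Product: 19 7‑(benzyloxy)‑2‑[4‑(benzyloxy)‑2,5‑dimethoxyphenyl]‑3,5,6,8‑tetramethoxy‑4H‑chromen‑4‑one
Conditions: CuI (10 mol %), 1,10‑phenanthroline (20 mol %), Cs2CO3, MeOH–toluene, 90 °C
Reagents that add atoms: methanol CO
Why: Ullmann‑type C–O coupling, in which phenanthroline‑ligated monovalent copper inserts into the C3–I bond and exchanges iodide for methoxide, is established for aryl and vinyl iodides, and the carbonate base keeps the free methoxide concentration low so that the pyranone should not be opened at C2.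

Step 13
Reactants: 19 7‑(benzyloxy)‑2‑[4‑(benzyloxy)‑2,5‑dimethoxyphenyl]‑3,5,6,8‑tetramethoxy‑4H‑chromen‑4‑one
Product: 20 5,7‑dihydroxy‑2‑(4‑hydroxy‑2,5‑dimethoxyphenyl)‑3,6,8‑trimethoxy‑4H‑chromen‑4‑one (5,7,4'‑trihydroxy‑3,6,8,2',5'‑pentamethoxyflavone)
Conditions: BCl3 (about 6 equiv), pentamethylbenzene, CH2Cl2, −78 → 0 °C; then aq. HCl
Reagents that add atoms: none
Why: BCl3 cleaves aryl benzyl ethers at low temperature (pentamethylbenzene traps the benzyl cation so that ring B is not C‑benzylated) and should remove only the methyl ether whose oxygen forms a six‑membered boron chelate with the C4 carbonyl, the 5‑OMe, while the 3‑, 6‑, 8‑, 2'‑ and 5'‑OMe groups lack that activation and persist.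

**Compound list**

1 | 2,6‑dimethoxyphenol (syringol) | COc1cccc(OC)c1O | starting material
2 | 2‑(benzyloxy)‑1,3‑dimethoxybenzene | COc1cccc(OC)c1OCc1ccccc1 | intermediate
3 | 3‑(benzyloxy)‑1,5‑dibromo‑2,4‑dimethoxybenzene | COc1c(Br)cc(Br)c(OC)c1OCc1ccccc1 | intermediate
4 | 3‑(benzyloxy)‑1,2,4,5‑tetramethoxybenzene | COc1cc(OC)c(OC)c(OCc2ccccc2)c1OC | intermediate
5 | [4‑(benzyloxy)‑2,3,5,6‑tetramethoxyphenyl]lithium | [Li]c1c(OC)c(OC)c(OCc2ccccc2)c(OC)c1OC | intermediate
6 | lithium [4‑(benzyloxy)‑2,3,5,6‑tetramethoxyphenyl](dimethylamino)methanolate | [Li]OC(N(C)C)c1c(OC)c(OC)c(OCc2ccccc2)c(OC)c1OC | intermediate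
7 | 4‑(benzyloxy)‑2,3,5,6‑tetramethoxybenzaldehyde | COc1c(C=O)c(OC)c(OC)c(OCc2ccccc2)c1OC | intermediate
8 | 2,5‑dimethoxybenzaldehyde | COc1ccc(OC)c(C=O)c1 | starting material
9 | 2,5‑dimethoxyphenyl formate | COc1ccc(OC)c(OC=O)c1 | intermediate
10 | 2,5‑dimethoxyphenol | COc1ccc(OC)c(O)c1 | intermediate
11 | 2‑(benzyloxy)‑1,4‑dimethoxybenzene | COc1ccc(OC)c(OCc2ccccc2)c1 | intermediate
12 | N‑[4‑(benzyloxy)‑2,5‑dimethoxybenzylidene]‑N‑methylmethanaminium chloride | COc1cc(OCc2ccccc2)c(OC)cc1C=[N+](C)C.[Cl-] | intermediate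
13 | 4‑(benzyloxy)‑2,5‑dimethoxybenzaldehyde | COc1cc(OCc2ccccc2)c(OC)cc1C=O | intermediate
14 | 1‑(benzyloxy)‑4‑ethynyl‑2,5‑dimethoxybenzene | C#Cc1cc(OC)c(OCc2ccccc2)cc1OC | intermediate
15 | lithium [4‑(benzyloxy)‑2,5‑dimethoxyphenyl]acetylide | [Li]C#Cc1cc(OC)c(OCc2ccccc2)cc1OC | intermediate
16 | rac‑1‑[4‑(benzyloxy)‑2,3,5,6‑tetramethoxyphenyl]‑3‑[4‑(benzyloxy)‑2,5‑dimethoxyphenyl]prop‑2‑yn‑1‑ol | OC(C#Cc1cc(OC)c(OCc2ccccc2)cc1OC)c1c(OC)c(OC)c(OCc2ccccc2)c(OC)c1OC | intermediate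
17 | 1‑[4‑(benzyloxy)‑2,3,5,6‑tetramethoxyphenyl]‑3‑[4‑(benzyloxy)‑2,5‑dimethoxyphenyl]prop‑2‑yn‑1‑one | O=C(C#Cc1cc(OC)c(OCc2ccccc2)cc1OC)c1c(OC)c(OC)c(OCc2ccccc2)c(OC)c1OC | intermediate
18 | 7‑(benzyloxy)‑2‑[4‑(benzyloxy)‑2,5‑dimethoxyphenyl]‑3‑iodo‑5,6,8‑trimethoxy‑4H‑chromen‑4‑one | COc1cc(-c2oc3c(OC)c(OCc4ccccc4)c(OC)c(OC)c3c(=O)c2I)c(OC)cc1OCc1ccccc1 | intermediate
19 | 7‑(benzyloxy)‑2‑[4‑(benzyloxy)‑2,5‑dimethoxyphenyl]‑3,5,6,8‑tetramethoxy‑4H‑chromen‑4‑one | COc1cc(-c2oc3c(OC)c(OCc4ccccc4)c(OC)c(OC)c3c(=O)c2OC)c(OC)cc1OCc1ccccc1 | intermediate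
20 | 5,7‑dihydroxy‑2‑(4‑hydroxy‑2,5‑dimethoxyphenyl)‑3,6,8‑trimethoxy‑4H‑chromen‑4‑one | COc1cc(-c2oc3c(OC)c(O)c(OC)c(O)c3c(=O)c2OC)c(OC)cc1O | target

**Step count**

Total steps: 13. Longest linear sequence: 9 steps (steps 1–4 then 9–13 from syringol 1, or steps 5–13 from 2,5‑dimethoxybenzaldehyde 8).

**Steps most likely to fail**

1. Step 11 (key step). Iodination of the electron‑rich ring B, or closure by the 2'‑methoxy oxygen onto the carbonyl‑side alkyne carbon, may outrun the 6‑endo closure.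
Fallback, setting out from aldehyde 7 (with alkyne 14) and coming back at 18: chelation‑controlled mono‑demethylation of 7 with MgI2·OEt2 should give 4‑(benzyloxy)‑2‑hydroxy‑3,5,6‑trimethoxybenzaldehyde F1 (the two ortho methoxy groups are equivalent). Addition of acetylide 15 (2.2 equiv, from 14 and n‑BuLi) should give 1‑[4‑(benzyloxy)‑2‑hydroxy‑3,5,6‑trimethoxyphenyl]‑3‑[4‑(benzyloxy)‑2,5‑dimethoxyphenyl]prop‑2‑yn‑1‑ol F2, and MnO2 oxidation the 2‑hydroxyaryl ynone F3. Et2NH in EtOH should then close ring C by amine conjugate addition followed by addition–elimination of the phenol, which can only give the six‑membered ring, to 7‑(benzyloxy)‑2‑[4‑(benzyloxy)‑2,5‑dimethoxyphenyl]‑5,6,8‑trimethoxy‑4H‑chromen‑4‑one F4. Lithiation of C3 with LDA in THF at −78 °C and quenching with I2 should return the route to 18.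

2. Step 12. Methoxide may add to C2 and open the pyranone, or the iodide may be lost reductively before C–O coupling occurs.
Fallback, setting out from 18 and coming back at 19: iodine–magnesium exchange with i‑PrMgCl·LiCl in THF at −40 °C should give the 3‑magnesiated flavone F5. Trapping with B(OMe)3 should give the dimethyl boronate F6, and oxidation in the same flask with NaBO3·4H2O the flavonol 7‑(benzyloxy)‑2‑[4‑(benzyloxy)‑2,5‑dimethoxyphenyl]‑3‑hydroxy‑5,6,8‑trimethoxy‑4H‑chromen‑4‑one F7. O‑Methylation of the 3‑hydroxyl with MeI and K2CO3 in acetone should give 19.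

3. Step 13. A second methyl ether may be lost (the 3‑OMe next to the carbonyl, or the 6‑OMe between the boron‑bound 5‑ and 7‑oxygens), or the 5‑OMe may be cleaved incompletely.
Fallback, setting out from 19 and coming back at 20: hydrogenolysis (H2, Pd/C, EtOAc–MeOH) should remove both benzyl groups without Lewis acid to give 7‑hydroxy‑2‑(4‑hydroxy‑2,5‑dimethoxyphenyl)‑3,5,6,8‑tetramethoxy‑4H‑chromen‑4‑one F8. Treatment with anhydrous AlCl3 in MeCN, a milder chelation‑driven demethylation that is selective for the 5‑position of polymethoxyflavones, should then give 20.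

**Further compounds**

F1 | step 11 | 4‑(benzyloxy)‑2‑hydroxy‑3,5,6‑trimethoxybenzaldehyde | Oc1c(C=O)c(OC)c(OC)c(OCc2ccccc2)c1OC
F2 | step 11 | rac‑1‑[4‑(benzyloxy)‑2‑hydroxy‑3,5,6‑trimethoxyphenyl]‑3‑[4‑(benzyloxy)‑2,5‑dimethoxyphenyl]prop‑2‑yn‑1‑ol | OC(C#Cc1cc(OC)c(OCc2ccccc2)cc1OC)c1c(O)c(OC)c(OCc2ccccc2)c(OC)c1OC
F3 | step 11 | 1‑[4‑(benzyloxy)‑2‑hydroxy‑3,5,6‑trimethoxyphenyl]‑3‑[4‑(benzyloxy)‑2,5‑dimethoxyphenyl]prop‑2‑yn‑1‑one | O=C(C#Cc1cc(OC)c(OCc2ccccc2)cc1OC)c1c(O)c(OC)c(OCc2ccccc2)c(OC)c1OC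
F4 | step 11 | 7‑(benzyloxy)‑2‑[4‑(benzyloxy)‑2,5‑dimethoxyphenyl]‑5,6,8‑trimethoxy‑4H‑chromen‑4‑one | COc1cc(-c2cc(=O)c3c(OC)c(OC)c(OCc4ccccc4)c(OC)c3o2)c(OC)cc1OCc1ccccc1
F5 | step 12 | {7‑(benzyloxy)‑2‑[4‑(benzyloxy)‑2,5‑dimethoxyphenyl]‑5,6,8‑trimethoxy‑4‑oxo‑4H‑chromen‑3‑yl}magnesium chloride | COc1cc(-c2oc3c(OC)c(OCc4ccccc4)c(OC)c(OC)c3c(=O)c2[Mg]Cl)c(OC)cc1OCc1ccccc1
F6 | step 12 | dimethyl {7‑(benzyloxy)‑2‑[4‑(benzyloxy)‑2,5‑dimethoxyphenyl]‑5,6,8‑trimethoxy‑4‑oxo‑4H‑chromen‑3‑yl}boronate | COc1cc(-c2oc3c(OC)c(OCc4ccccc4)c(OC)c(OC)c3c(=O)c2B(OC)OC)c(OC)cc1OCc1ccccc1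
F7 | step 12 | 7‑(benzyloxy)‑2‑[4‑(benzyloxy)‑2,5‑dimethoxyphenyl]‑3‑hydroxy‑5,6,8‑trimethoxy‑4H‑chromen‑4‑one | COc1cc(-c2oc3c(OC)c(OCc4ccccc4)c(OC)c(OC)c3c(=O)c2O)c(OC)cc1OCc1ccccc1
F8 | step 13 | 7‑hydroxy‑2‑(4‑hydroxy‑2,5‑dimethoxyphenyl)‑3,5,6,8‑tetramethoxy‑4H‑chromen‑4‑one | COc1cc(-c2oc3c(OC)c(O)c(OC)c(OC)c3c(=O)c2OC)c(OC)cc1O
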